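With the target numbered as a bicyclo[9.3.1]pentadecane (C1 and C11 bridgeheads, C12 the spiro carbon, C15 the quaternary carbon), the plan rests on opening the cyclohexane ring C1–C14–C13–C12–C11–C15 at C12–C13 and C11–C15. The key step is an intramolecular Diels–Alder reaction between a 2-silyloxycyclohexa-1,3-diene, whose termini are C13 and C15, and an (E)-nitroalkene (C11=C12) hung from C1 on the (Z,Z)-nine-carbon chain. It closes the twelve-membered ring and the cyclohexane together and sets C11 and C15 from C1. The temporary two-carbon bridge, which exploits the 1,4-relationship of C13 and C15, is later cut to the C15 carboxyl group; the nitro group becomes the C12 ketone.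

Key step: step 11

Assumption: (2E)-4-{[tert-butyl(diphenyl)silyl]oxy}but-2-enal and 5-iodo-2-methylpent-2-ene are treated as purchasable building blocks (otherwise each is one or two routine steps from (Z)-but-2-ene-1,4-diol and from 5-bromo-2-methylpent-2-ene).

Locants: target numbering C1–C15 is used for the tricyclic intermediates, whose temporary bridge carbons are C16 (on C15) and C17 (on C13). Ring carbons C1, C2, C3, C4, C5, C6 of the cyclohexenones become C16, C17, C13, C14, C1, C15.

Step 1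
Reactants: 1 2-(2-bromoethyl)-1,3-dioxolane; 2 propyne; 3 oxirane
Product: 6 (3Z)-6-(1,3-dioxolan-2-yl)-4-methylhex-3-en-1-ol, via Grignard reagent 4 (not isolated), via alkenylcopper 5 (not isolated)
Conditions: Mg, THF, 25 °C; CuBr·SMe2, Et2O/Me2S, −45 °C; propyne, −25 °C; pent-1-ynyllithium, HMPA, then oxirane, −40 to 0 °C; aq. NH4Cl
Reagents that add atoms: none
Why: carbocupration of propyne (Normant type) adds the alkyl group and copper syn with copper on the terminal carbon, so the epoxide-opening product carries the two chain carbons cis on the trisubstituted alkene (the later C7=C8, Z).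

Step 2
Reactants: 6 (3Z)-6-(1,3-dioxolan-2-yl)-4-methylhex-3-en-1-ol
Product: 7 2-[(3Z)-6-bromo-3-methylhex-3-en-1-yl]-1,3-dioxolane
Conditions: CBr4, PPh3, 2,6-lutidine, CH2Cl2, 0 °C
Reagents that add atoms: tetrabromomethane, BrC(Br)(Br)Br
Why: Appel bromination of the primary alcohol runs under buffered non-acidic conditions that leave the acetal and the Z-alkene untouched.

Step 3
Reactants: 7 2-[(3Z)-6-bromo-3-methylhex-3-en-1-yl]-1,3-dioxolane; 2 propyne
Product: 10 2-[(3Z,7Z)-8-iodo-3,7-dimethylocta-3,7-dien-1-yl]-1,3-dioxolane, via Grignard reagent 8 (not isolated), via alkenylcopper 9 (not isolated)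
Conditions: Mg, THF, 30 °C; CuBr·SMe2, Et2O/Me2S, −45 °C; propyne, −25 °C; I2, THF, −60 to 0 °C
Reagents that add atoms: iodine, II
Why: a second syn-carbocupration of propyne followed by iodinolysis of the carbon–copper bond with retention gives the (Z)-alkenyl iodide with iodine cis to the chain (the later C3=C4, Z).

Step 4
Reactants: 11 (2E)-4-{[tert-butyl(diphenyl)silyl]oxy}but-2-enal; 12 tert-butyl 3-oxobutanoate
Product: 15 (5S)-5-({[tert-butyl(diphenyl)silyl]oxy}methyl)cyclohex-2-en-1-one, via Michael adduct 13 (not isolated), via keto ester 14 (not isolated)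
Conditions: (R)-2-{bis[3,5-bis(trifluoromethyl)phenyl][(trimethylsilyl)oxy]methyl}pyrrolidine (10 mol%), PhCO2H (10 mol%), toluene, 20 °C; then p-TsOH (20 mol%), toluene, 80 °C
Reagents that add atoms: none
Why: iminium-catalysed Michael addition of the keto ester to the enal, with attack anti to the shielding diaryl(silyloxy)methyl group of the (R)-catalyst, sets C5 as S (the later C1), and acid-promoted aldol condensation with loss of isobutene and CO2 (organocatalytic Robinson-type annulation) closes the cyclohexenone.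

Step 5
Reactants: 15 (5S)-5-({[tert-butyl(diphenyl)silyl]oxy}methyl)cyclohex-2-en-1-one; 16 5-iodo-2-methylpent-2-ene
Product: 18 (5S,6R)-5-({[tert-butyl(diphenyl)silyl]oxy}methyl)-6-(4-methylpent-3-en-1-yl)cyclohex-2-en-1-one, via lithium dienolate 17 (not isolated)
Conditions: LDA, THF, −78 °C; then 16, HMPA, −78 to −30 °C
Reagents that add atoms: none
Why: kinetic deprotonation at C6 gives the cross-conjugated dienolate, whose alkylation (enolate alkylation) occurs anti to the C5 substituent, although the new C6 centre is planarised again in step 11.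

Step 6
Reactants: 18 (5S,6R)-5-({[tert-butyl(diphenyl)silyl]oxy}methyl)-6-(4-methylpent-3-en-1-yl)cyclohex-2-en-1-one
Product: 19 (5S,6R)-5-(hydroxymethyl)-6-(4-methylpent-3-en-1-yl)cyclohex-2-en-1-one
Conditions: HF·pyridine, pyridine, THF, 0 to 20 °C
Reagents that add atoms: none
Why: fluoride-mediated silyl ether cleavage under mildly acidic conditions avoids base-induced oxa-Michael addition to the enone.

Step 7
Reactants: 19 (5S,6R)-5-(hydroxymethyl)-6-(4-methylpent-3-en-1-yl)cyclohex-2-en-1-one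
Product: 20 (5S,6R)-5-(iodomethyl)-6-(4-methylpent-3-en-1-yl)cyclohex-2-en-1-one
Conditions: I2, PPh3, imidazole, CH2Cl2, 0 °C
Reagents that add atoms: iodine, II
Why: Appel-type iodination converts the primary alcohol into the iodide under neutral conditions that do not touch the enone or the trisubstituted alkene.

Step 8
Reactants: 20 (5S,6R)-5-(iodomethyl)-6-(4-methylpent-3-en-1-yl)cyclohex-2-en-1-one; 10 2-[(3Z,7Z)-8-iodo-3,7-dimethylocta-3,7-dien-1-yl]-1,3-dioxolane
Product: 22 (5R,6R)-5-[(2Z,6Z)-9-(1,3-dioxolan-2-yl)-3,7-dimethylnona-2,6-dien-1-yl]-6-(4-methylpent-3-en-1-yl)cyclohex-2-en-1-one, via alkylzinc iodide 21 (not isolated)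
Conditions: Zn dust (activated by TMSCl and 1,2-dibromoethane), LiCl, THF, 25 °C; then 10, Pd(dppf)Cl2 (5 mol%), THF/NMP, 40 °C
Reagents that add atoms: none
Why: zinc inserts into the primary carbon–iodine bond and the Negishi sp3–sp2 cross-coupling keeps the geometry of the alkenyl iodide, which fixes the 2Z alkene of the tether.

Step 9
Reactants: 22 (5R,6R)-5-[(2Z,6Z)-9-(1,3-dioxolan-2-yl)-3,7-dimethylnona-2,6-dien-1-yl]-6-(4-methylpent-3-en-1-yl)cyclohex-2-en-1-one
Product: 23 (5R,6R)-5-[(2Z,6Z)-3,7-dimethyl-10-oxodeca-2,6-dien-1-yl]-6-(4-methylpent-3-en-1-yl)cyclohex-2-en-1-one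
Conditions: PPTS (20 mol%), acetone/H2O 9:1, 55 °C
Reagents that add atoms: water, O
Why: mild acid-catalysed acetal hydrolysis (transacetalisation to acetone) frees the aldehyde without isomerising the skipped Z-alkenes or the enone.

Step 10
Reactants: 23 (5R,6R)-5-[(2Z,6Z)-3,7-dimethyl-10-oxodeca-2,6-dien-1-yl]-6-(4-methylpent-3-en-1-yl)cyclohex-2-en-1-one
Product: 25 (5R,6R)-5-[(2Z,6Z,10E)-3,7-dimethyl-11-nitroundeca-2,6,10-trien-1-yl]-6-(4-methylpent-3-en-1-yl)cyclohex-2-en-1-one, via nitro alcohol 24 (not isolated)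
Conditions: MeNO2 (10 equiv), Et3N (0.2 equiv), THF, 0 °C; then MsCl, Et3N, CH2Cl2, −20 to 0 °C
Reagents that add atoms: nitromethane, C[N+](=O)[O-]
Why: the Henry reaction of the unhindered aldehyde should be much faster than conjugate addition of nitronate to the enone under weak amine base, and mesylation with E1cB elimination gives the conjugated (E)-nitroalkene.

Step 11
Reactants: 25 (5R,6R)-5-[(2Z,6Z,10E)-3,7-dimethyl-11-nitroundeca-2,6,10-trien-1-yl]-6-(4-methylpent-3-en-1-yl)cyclohex-2-en-1-one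
Product: 27 tricyclic silyl enol ether (target skeleton with the bridge C15–C16(OTBS)=C17–C13 and a nitro group on C12), via silyloxydiene 26 (not isolated)
Conditions: TBSOTf (1.3 equiv), Et3N (2 equiv), CH2Cl2, −78 to 0 °C; filtration through basic alumina; then toluene (0.001 M), BHT, 90 °C
Reagents that add atoms: tert-butyldimethylsilyl trifluoromethanesulfonate, CC(C)(C)[Si](C)(C)OS(=O)(=O)C(F)(F)F
Why: Soft enolisation towards the tertiary C6 gives the cross-conjugated 2-silyloxydiene, which undergoes a thermal, asynchronous normal-demand intramolecular Diels–Alder reaction in which the enol-ether carbon C15 attacks the nitroalkene β-carbon C11 and C12 closes onto C13. The closest known reaction type is the Diels–Alder (double Michael) addition of 2-silyloxycyclohexa-1,3-dienes or cyclohexenone dienolates to nitroalkenes giving bicyclo[2.2.2]octanones, together with macrocyclic intramolecular Diels–Alder reactions. The twelve-membered ring (C1 to C11 and C15) closes as the tether ring of the cycloaddition, while the six-membered ring C1–C14–C13–C12–C11–C15 and the temporary bicyclo[2.2.2]octene close by suprafacial [4+2] addition across C15 and C13. C15 and C11 are set by the existing C1 centre, because the dienophile adds to the diene face anti to the C1–C2 bond (the long tether can wrap around the C1–H edge) with the nitro group endo, which places the C11–C10 bond exo as the (E)-alkene demands; C12 is set too but is erased in step 13. The step needs regioselectivity, secured by the silyloxy group that makes C15 the nucleophilic diene terminus, and intra- over intermolecular reaction, secured by high dilution.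

Step 12
Reactants: 27 tricyclic silyl enol ether
Product: 29 tricyclic nitro ketol (C16 ketone, C17 hydroxyl), via silyloxy ketone 28 (not isolated)
Conditions: dimethyldioxirane (1.05 equiv), acetone/CH2Cl2, −78 °C; then HF·pyridine, THF, 0 °C
Reagents that add atoms: dimethyldioxirane, CC1(C)OO1
Why: in this Rubottom oxidation the electron-rich silyl enol ether should be epoxidised far faster than the trisubstituted alkenes at −78 °C, the silyloxy epoxide rearranges to the α-silyloxy ketone that is then desilylated, and the configuration of the new carbinol C17 is of no consequence.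

Step 13
Reactants: 29 tricyclic nitro ketol
Product: 31 tricyclic hydroxy diketone (C12 and C16 ketones, C17 hydroxyl), via potassium nitronate 30 (not isolated)
Conditions: KOtBu (1.05 equiv), THF, −20 °C; then aq. TiCl3, NH4OAc (pH 5–6), 0 to 20 °C
Reagents that add atoms: water, O
Why: the reductive Nef reaction converts the secondary nitronate through the imine into the C12 ketone under buffered conditions that should spare the ketol, the alkenes and the C11 stereocentre.

Step 14
Reactants: 31 tricyclic hydroxy diketone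
Product: 33 (1R,3Z,7Z,11R,15S)-4,8-dimethyl-15-(4-methylpent-3-en-1-yl)-12-oxobicyclo[9.3.1]pentadeca-3,7-diene-15-carboxylic acid, via formyl keto acid 32 (not isolated)
Conditions: NaIO4, THF/H2O, 20 °C; then K2CO3, MeOH/H2O, 0 °C; acidify to pH 4
Reagents that add atoms: water, O
Why: periodate cleavage of the α-ketol turns C16 into the C15 carboxyl group and C17 into a formyl group on C13, which as a β-keto aldehyde is lost by retro-Claisen deformylation, so the temporary bridge is excised without touching C1, C11 or C15.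

Step 15
Reactants: 33 (1R,3Z,7Z,11R,15S)-4,8-dimethyl-15-(4-methylpent-3-en-1-yl)-12-oxobicyclo[9.3.1]pentadeca-3,7-diene-15-carboxylic acid
Product: 34 (1R,3Z,7Z,11R,12S,15S)-4,8-dimethyl-15-(4-methylpent-3-en-1-yl)spiro[bicyclo[9.3.1]pentadeca-3,7-diene-12,2'-oxirane]-15-carboxylic acid (CNP0116395.1)
Conditions: Me3S+ I− (3 equiv), KHMDS (3 equiv), THF/DMSO, −10 to 20 °C; NaH2PO4 buffer (pH 5) work-up at 0 °C
Reagents that add atoms: trimethylsulfonium iodide, C[S+](C)C.[I-]
Why: in this Corey–Chaykovsky epoxidation of the carboxylate the sulfonium ylide should add irreversibly to the C12 ketone from the face anti to the homoprenyl chain on C15 and to the C11–C10 bond, which places the new CH2 cis and the oxygen trans to the carboxyl group (12S).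

Compound list
1 | 2-(2-bromoethyl)-1,3-dioxolane | BrCCC1OCCO1 | starting material
2 | propyne | CC#C | starting material
3 | oxirane | C1CO1 | starting material
4 | [2-(1,3-dioxolan-2-yl)ethyl]magnesium bromide | Br[Mg]CCC1OCCO1 | intermediate
5 | [(1Z)-4-(1,3-dioxolan-2-yl)-2-methylbut-1-en-1-yl]copper (monovalent copper, MgBr2 complex) | [Cu]/C=C(/C)CCC1OCCO1 | intermediate
6 | (3Z)-6-(1,3-dioxolan-2-yl)-4-methylhex-3-en-1-ol | OCC/C=C(/C)CCC1OCCO1 | intermediate
7 | 2-[(3Z)-6-bromo-3-methylhex-3-en-1-yl]-1,3-dioxolane | BrCC/C=C(/C)CCC1OCCO1 | intermediate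
8 | [(3Z)-6-(1,3-dioxolan-2-yl)-4-methylhex-3-en-1-yl]magnesium bromide | Br[Mg]CC/C=C(/C)CCC1OCCO1 | intermediate
9 | [(1Z,5Z)-8-(1,3-dioxolan-2-yl)-2,6-dimethylocta-1,5-dien-1-yl]copper (monovalent copper) | [Cu]/C=C(/C)CC/C=C(/C)CCC1OCCO1 | intermediate
10 | 2-[(3Z,7Z)-8-iodo-3,7-dimethylocta-3,7-dien-1-yl]-1,3-dioxolane | I/C=C(/C)CC/C=C(/C)CCC1OCCO1 | intermediate
11 | (2E)-4-{[tert-butyl(diphenyl)silyl]oxy}but-2-enal | O=C/C=C/CO[Si](c1ccccc1)(c1ccccc1)C(C)(C)C | starting material
12 | tert-butyl 3-oxobutanoate | CC(=O)CC(=O)OC(C)(C)C | starting material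
13 | tert-butyl (3S)-2-acetyl-3-({[tert-butyl(diphenyl)silyl]oxy}methyl)-5-oxopentanoate (C2 epimers) | CC(=O)C(C(=O)OC(C)(C)C)[C@@H](CO[Si](c1ccccc1)(c1ccccc1)C(C)(C)C)CC=O | intermediate
14 | tert-butyl (6S)-6-({[tert-butyl(diphenyl)silyl]oxy}methyl)-2-oxocyclohex-3-ene-1-carboxylate (C1 epimers) | O=C1C=CC[C@H](CO[Si](c2ccccc2)(c2ccccc2)C(C)(C)C)C1C(=O)OC(C)(C)C | intermediate
15 | (5S)-5-({[tert-butyl(diphenyl)silyl]oxy}methyl)cyclohex-2-en-1-one | O=C1C=CC[C@H](CO[Si](c2ccccc2)(c2ccccc2)C(C)(C)C)C1 | intermediate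
16 | 5-iodo-2-methylpent-2-ene | CC(C)=CCCI | starting material
17 | cross-conjugated lithium dienolate of 15 (O–Li on C1, C1=C6 and C2=C3, C5 unchanged) | [Li]OC1=C[C@@H](CO[Si](c2ccccc2)(c2ccccc2)C(C)(C)C)CC=C1 | intermediate
18 | (5S,6R)-5-({[tert-butyl(diphenyl)silyl]oxy}methyl)-6-(4-methylpent-3-en-1-yl)cyclohex-2-en-1-one | O=C1C=CC[C@H](CO[Si](c2ccccc2)(c2ccccc2)C(C)(C)C)[C@H]1CCC=C(C)C | intermediate
19 | (5S,6R)-5-(hydroxymethyl)-6-(4-methylpent-3-en-1-yl)cyclohex-2-en-1-one | O=C1C=CC[C@H](CO)[C@H]1CCC=C(C)C | intermediate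
20 | (5S,6R)-5-(iodomethyl)-6-(4-methylpent-3-en-1-yl)cyclohex-2-en-1-one | O=C1C=CC[C@H](CI)[C@H]1CCC=C(C)C | intermediate
21 | alkylzinc iodide of 20 (CH2ZnI in place of CH2I, both stereocentres as in 20) | O=C1C=CC[C@H](C[Zn]I)[C@H]1CCC=C(C)C | intermediate
22 | (5R,6R)-5-[(2Z,6Z)-9-(1,3-dioxolan-2-yl)-3,7-dimethylnona-2,6-dien-1-yl]-6-(4-methylpent-3-en-1-yl)cyclohex-2-en-1-one | O=C1C=CC[C@H](C/C=C(/C)CC/C=C(/C)CCC2OCCO2)[C@H]1CCC=C(C)C | intermediate
23 | (5R,6R)-5-[(2Z,6Z)-3,7-dimethyl-10-oxodeca-2,6-dien-1-yl]-6-(4-methylpent-3-en-1-yl)cyclohex-2-en-1-one | O=C1C=CC[C@H](C/C=C(/C)CC/C=C(/C)CCC=O)[C@H]1CCC=C(C)C | intermediate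
24 | (5R,6R)-5-[(2Z,6Z)-10-hydroxy-3,7-dimethyl-11-nitroundeca-2,6-dien-1-yl]-6-(4-methylpent-3-en-1-yl)cyclohex-2-en-1-one (carbinol epimers) | O=C1C=CC[C@H](C/C=C(/C)CC/C=C(/C)CCC(O)C[N+](=O)[O-])[C@H]1CCC=C(C)C | intermediate
25 | (5R,6R)-5-[(2Z,6Z,10E)-3,7-dimethyl-11-nitroundeca-2,6,10-trien-1-yl]-6-(4-methylpent-3-en-1-yl)cyclohex-2-en-1-one | O=C1C=CC[C@H](C/C=C(/C)CC/C=C(/C)CC/C=C/[N+](=O)[O-])[C@H]1CCC=C(C)C | intermediate
26 | tert-butyl{[(6R)-6-[(2Z,6Z,10E)-3,7-dimethyl-11-nitroundeca-2,6,10-trien-1-yl]-1-(4-methylpent-3-en-1-yl)cyclohexa-1,3-dien-2-yl]oxy}dimethylsilane | CC(C)=CCCC1=C(O[Si](C)(C)C(C)(C)C)C=CC[C@@H]1C/C=C(/C)CC/C=C(/C)CC/C=C/[N+](=O)[O-] | intermediate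
27 | tricyclic silyl enol ether: (3Z,7Z)-4,8-dimethyl-15-(4-methylpent-3-en-1-yl)-12-nitrobicyclo[9.3.1]pentadeca-3,7-diene with the bridge C15–C16(OTBS)=C17–C13; C1, C11, C15 as in the target; the bridge and the nitro group lie on the ring face that carries the C1–C2 bond, the C11–C10 bond on the opposite face | CC(C)=CCC[C@]1(C(O[Si](C)(C)C(C)(C)C)=C3)[C@H]2C/C=C(/C)CC/C=C(/C)CC[C@H]1[C@H]([N+](=O)[O-])[C@H]3C2 | intermediate
28 | as 27 with a C16 ketone and OTBS on C17 (C17 epimers) | CC(C)=CCC[C@]1(C(=O)C3O[Si](C)(C)C(C)(C)C)[C@H]2C/C=C(/C)CC/C=C(/C)CC[C@H]1[C@H]([N+](=O)[O-])[C@H]3C2 | intermediate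
29 | tricyclic nitro ketol: as 27 with a C16 ketone and OH on C17 (C17 epimers) | CC(C)=CCC[C@]1(C(=O)C3O)[C@H]2C/C=C(/C)CC/C=C(/C)CC[C@H]1[C@H]([N+](=O)[O-])[C@H]3C2 | intermediate
30 | potassium nitronate of 29 (C12=NO2 K) | CC(C)=CCC[C@]1(C(=O)C3O)[C@H]2C/C=C(/C)CC/C=C(/C)CC[C@H]1C(=[N+]([O-])[O-])[C@H]3C2.[K+] | intermediate
31 | tricyclic hydroxy diketone: as 29 with a C12 ketone in place of CH–NO2 | CC(C)=CCC[C@]1(C(=O)C3O)[C@H]2C/C=C(/C)CC/C=C(/C)CC[C@H]1C(=O)[C@H]3C2 | intermediate
32 | (1S,3Z,7Z,11R,15S)-13-formyl-4,8-dimethyl-15-(4-methylpent-3-en-1-yl)-12-oxobicyclo[9.3.1]pentadeca-3,7-diene-15-carboxylic acid (C13 epimers or enol) | CC(C)=CCC[C@]1(C(=O)O)[C@H]2C/C=C(/C)CC/C=C(/C)CC[C@H]1C(=O)C(C=O)C2 | intermediate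
33 | (1R,3Z,7Z,11R,15S)-4,8-dimethyl-15-(4-methylpent-3-en-1-yl)-12-oxobicyclo[9.3.1]pentadeca-3,7-diene-15-carboxylic acid | CC(C)=CCC[C@]1(C(=O)O)[C@H]2C/C=C(/C)CC/C=C(/C)CC[C@H]1C(=O)CC2 | intermediate
34 | (1R,3Z,7Z,11R,12S,15S)-4,8-dimethyl-15-(4-methylpent-3-en-1-yl)spiro[bicyclo[9.3.1]pentadeca-3,7-diene-12,2'-oxirane]-15-carboxylic acid | CC(C)=CCC[C@]1(C(=O)O)[C@H]2C/C=C(/C)CC/C=C(/C)CC[C@H]1[C@@]1(CC2)CO1 | target

Total step count: 15. Longest linear sequence: 12 steps (steps 4 to 15, from 11 and 12; the chain fragment 10 enters at step 8).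

Steps most likely to fail

Step 11. At high dilution the tethered cycloaddition may be outrun by bimolecular addition and oligomerisation, or the tether may deliver the nitroalkene to the wrong diene face. The fallback sets out from 18 and 10 and comes back at 31; it makes the two ring bonds in a bimolecular cycloaddition and closes the twelve-membered ring afterwards at C2–C3. The acetal of 10 is hydrolysed (PPTS, aqueous acetone) to (4Z,8Z)-9-iodo-4,8-dimethylnona-4,8-dienal F1, which Henry reaction and mesylate elimination convert into (1E,5Z,9Z)-10-iodo-5,9-dimethyl-1-nitrodeca-1,5,9-triene F2. Enone 18 is silylated (TBSOTf, Et3N) to the silyloxydiene F3. F3 and F2 are combined in a Diels–Alder reaction (toluene, 1 M, 60 °C), where addition anti to the silyloxymethyl group with the nitro group endo is the established course, to give the bicyclo[2.2.2]octene adduct F4. Rubottom oxidation (dimethyldioxirane) and TBAF/AcOH, which removes both silyl groups, give the nitro ketol alcohol F5. The Nef reaction (KOtBu, then TiCl3/NH4OAc) gives the hydroxy diketone alcohol F6, and I2/PPh3/imidazole converts its primary hydroxyl into the iodide F7. An intramolecular Negishi coupling (Zn, LiCl, then Pd(dppf)Cl2, THF, 0.002 M) then gives 31.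

Step 12. Dimethyldioxirane may epoxidise the trisubstituted alkenes in competition with the silyl enol ether. The fallback sets out from 27 and comes back at 31; it inverts the order of the two oxidations and uses an enolate instead of the enol ether. HF·pyridine hydrolyses 27 to the tricyclic nitro ketone F8 and the Nef reaction (KOtBu, then TiCl3/NH4OAc) gives the tricyclic diketone F9. Kinetic deprotonation (LiHMDS, THF, −78 °C) at C17, the only unhindered α-position, and hydroxylation with 2-(phenylsulfonyl)-3-phenyloxaziridine, which does not epoxidise alkenes, then give 31.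

Step 15. The ylide may add with poor facial selectivity, and the free carboxylate may be methylated or may open the new epoxide during work-up. The fallback sets out from 33 and comes back at 34; it protects the acid and moves the stereocontrol from kinetic to thermodynamic. The acid is alkylated (allyl bromide, K2CO3, DMF) to the allyl ester F10. Dimethylsulfoxonium methylide (Me3S(O)+ I−, NaH, DMSO), whose betaine forms reversibly, gives the epoxy allyl ester F11. Pd(PPh3)4 and morpholine remove the allyl group under neutral conditions to give 34.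

Further compounds
F1 | step 11 | (4Z,8Z)-9-iodo-4,8-dimethylnona-4,8-dienal | I/C=C(/C)CC/C=C(/C)CCC=O
F2 | step 11 | (1E,5Z,9Z)-10-iodo-5,9-dimethyl-1-nitrodeca-1,5,9-triene | I/C=C(/C)CC/C=C(/C)CC/C=C/[N+](=O)[O-]
F3 | step 11 | tert-butyl{[(6S)-6-({[tert-butyl(diphenyl)silyl]oxy}methyl)-1-(4-methylpent-3-en-1-yl)cyclohexa-1,3-dien-2-yl]oxy}dimethylsilane | CC(C)=CCCC1=C(O[Si](C)(C)C(C)(C)C)C=CC[C@@H]1CO[Si](c1ccccc1)(c1ccccc1)C(C)(C)C
F4 | step 11 | bicyclo[2.2.2]octene adduct (as 27 but with the C2–C3 bond open: CH2OTBDPS on C1 and the (3Z,7Z)-8-iodo-3,7-dimethylocta-3,7-dienyl chain on C11) | CC(C)=CCC[C@](C(O[Si](C)(C)C(C)(C)C)=C3)([C@H]2CO[Si](c4ccccc4)(c4ccccc4)C(C)(C)C)[C@@H](CC/C(C)=C\CC/C(C)=C\I)[C@H]([N+](=O)[O-])[C@H]3C2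
F5 | step 11 | nitro ketol alcohol (as F4 with a C16 ketone, OH on C17 and CH2OH on C1) | CC(C)=CCC[C@](C(=O)C3O)([C@H]2CO)[C@@H](CC/C(C)=C\CC/C(C)=C\I)[C@H]([N+](=O)[O-])[C@H]3C2
F6 | step 11 | hydroxy diketone alcohol (as F5 with a C12 ketone) | CC(C)=CCC[C@](C(=O)C3O)([C@H]2CO)[C@@H](CC/C(C)=C\CC/C(C)=C\I)C(=O)[C@H]3C2
F7 | step 11 | hydroxy diketone diiodide (as F6 with CH2I on C1) | CC(C)=CCC[C@](C(=O)C3O)([C@H]2CI)[C@@H](CC/C(C)=C\CC/C(C)=C\I)C(=O)[C@H]3C2
F8 | step 12 | tricyclic nitro ketone (as 29 without the C17 hydroxyl) | CC(C)=CCC[C@]1(C(=O)C3)[C@H]2C/C=C(/C)CC/C=C(/C)CC[C@H]1[C@H]([N+](=O)[O-])[C@H]3C2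
F9 | step 12 | tricyclic diketone (as 31 without the C17 hydroxyl) | CC(C)=CCC[C@]1(C(=O)C3)[C@H]2C/C=C(/C)CC/C=C(/C)CC[C@H]1C(=O)[C@H]3C2
F10 | step 15 | prop-2-en-1-yl ester of 33 | CC(C)=CCC[C@]1(C(=O)OCC=C)[C@H]2C/C=C(/C)CC/C=C(/C)CC[C@H]1C(=O)CC2
F11 | step 15 | prop-2-en-1-yl ester of 34 | CC(C)=CCC[C@]1(C(=O)OCC=C)[C@H]2C/C=C(/C)CC/C=C(/C)CC[C@H]1[C@@]1(CC2)CO1
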